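**Plan**

- Central ring numbering: C1 carries the methide carbon, C2 the resorcinol ring, C3 and C4 are CH, C5 carries CH2OH, C6 the arylethynyl group.
- Retrosynthesis first undoes the quinone methide (five O–CH3 bonds, loss of water from a bis(4-methoxyphenyl) carbinol), then cuts one carbinol–anisyl bond back to a diaryl ketone and takes CH2OH back to a methyl ester.
- The central benzene is then cut at C6–C1 and C3–C2. C3–H, C4–H, C5 (ester) and C6 (alkyne) map onto C3–C6 of a 6-alkynyl-2-pyrone-5-carboxylate, and C1 (aroyl) and C2 (resorcinol ring) are the two carbons of a push–pull ynone.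
- Forward: the pyrone ring closes by Michael addition–lactonisation, the ynone comes from an acyl Sonogashira coupling, the central benzene forms by cycloaddition with loss of CO2, and Grignard addition, ester reduction and demethylation finish the target.
- Stereochemistry: the target has no stereocentre, and the two para-oxygenated rings on the methide carbon exchange by tautomerism, so nothing needs to be controlled.

Key step: step 4

Assumption: BBr3 is taken to exchange the benzylic hydroxyl for bromide while it cleaves the ethers, so step 7 ends with a buffered hydrolysis; if the alcohol survives as its borate, the same work-up should give the target directly.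

Step 1
Reactants: 1 3-(4-methoxyphenyl)propiolic acid; 2 potassium methyl malonate
Product: 5 methyl 5-(4-methoxyphenyl)-3-oxopent-4-ynoate, via acyl imidazolide 3 (not isolated), via acylmalonic half ester 4 (not isolated)
Conditions: CDI, THF, rt; add to 2, MgCl2, Et3N, MeCN, rt; 1 M HCl work-up
Reagents that add atoms: none
Why: Masamune–Brooks homologation, in which the acyl imidazolide C-acylates the magnesium enolate of the malonate half ester and the acylmalonate loses CO2 on acidification, is a standard entry to alkynyl β-keto esters, and the 4-methoxyphenyl group should damp conjugate addition of imidazole to the triple bond.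

Step 2
Reactants: 5 methyl 5-(4-methoxyphenyl)-3-oxopent-4-ynoate; 6 methyl propiolate
Product: 8 methyl 6-[(4-methoxyphenyl)ethynyl]-2-oxo-2H-pyran-5-carboxylate, via acylglutaconate 7 (not isolated)
Conditions: 6 (1.3 equiv), Cs2CO3 (0.2 equiv), MeCN, 0 °C to rt, then 60 °C
Reagents that add atoms: none
Why: Base-catalysed Michael addition–lactonisation of a β-keto ester with a propiolate (the classical 2-pyrone-5-carboxylate synthesis) should apply, since the enolate carbon adds to the unhindered terminal alkynoate faster than to the aryl-capped ynone and the enol oxygen of Z-configured 7 then closes the ring by 6-exo-trig acylation with loss of methanol.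

Step 3
Reactants: 9 1-ethynyl-2,4-dimethoxybenzene; 10 4-methoxybenzoyl chloride
Product: 11 3-(2,4-dimethoxyphenyl)-1-(4-methoxyphenyl)prop-2-yn-1-one
Conditions: PdCl2(PPh3)2 (2 mol %), CuI (4 mol %), Et3N (1.5 equiv), THF, rt
Reagents that add atoms: none
Why: Acyl Sonogashira coupling of a terminal aryl alkyne with an aroyl chloride under PdCl2(PPh3)2/CuI catalysis gives diaryl ynones directly at room temperature, and the amine only has to take up HCl.

Step 4
Reactants: 8 methyl 6-[(4-methoxyphenyl)ethynyl]-2-oxo-2H-pyran-5-carboxylate; 11 3-(2,4-dimethoxyphenyl)-1-(4-methoxyphenyl)prop-2-yn-1-one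
Product: 13 methyl 4-(2,4-dimethoxyphenyl)-3-(4-methoxybenzoyl)-2-[(4-methoxyphenyl)ethynyl]benzoate, via bridged lactone 12 (not isolated)
Conditions: 11 (1.5 equiv), 1,2-dichlorobenzene (1 M), sealed tube, 180 °C
Reagents that add atoms: none
Why: The pyrone diene (C3=C4–C5=C6, numbering carried over to the central ring) and the ynone triple bond should combine thermally in a concerted but asynchronous [4+2] cycloaddition to the 2-oxabicyclo[2.2.2]octadienone 12, which aromatises at once by retro-[4+2] expulsion of CO2; the closest known reaction is the Diels–Alder/decarboxylation of 2-pyrone-5-carboxylates with alkynes to benzoates. The central benzene ring thus closes by an intermolecular [4+2] cycloaddition that forms C6–C1 and C3–C2, and the cycloreversion only removes the lactone bridge. No stereocentre survives, because the two bridgeheads of racemic 12 become aromatic carbons. The step needs regioselectivity and site selectivity: pyrone C6, β to the ester and vinylogously activated by the lactone carbonyl, is the electrophilic terminus and C3 the nucleophilic one, while in the push–pull ynone the acyl-bearing carbon has the larger HOMO coefficient and the aryl-bearing carbon is stabilised as a cation by the 2,4-dimethoxyphenyl ring, so both frontier-orbital pairings join C6 to the acyl carbon and C3 to the aryl carbon. The diaryl alkynes of 8 and 13 are unpolarised and flanked by ortho substituents, and the excess of 11 should keep them from competing as dienophiles.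

Step 5
Reactants: 13 methyl 4-(2,4-dimethoxyphenyl)-3-(4-methoxybenzoyl)-2-[(4-methoxyphenyl)ethynyl]benzoate; 14 4-methoxyphenylmagnesium bromide
Product: 15 methyl 4-(2,4-dimethoxyphenyl)-3-[hydroxybis(4-methoxyphenyl)methyl]-2-[(4-methoxyphenyl)ethynyl]benzoate
Conditions: LaCl3·2LiCl (1 equiv), THF, rt; then 14 (1.3 equiv), 0 °C; aq. NH4Cl
Reagents that add atoms: none
Why: LaCl3·2LiCl-promoted Grignard 1,2-addition to the diaryl ketone should be chemoselective because the oxophilic lanthanum salt activates the hindered, twisted benzophenone carbonyl while aryl Grignard reagents attack methyl benzoates only slowly at 0 °C, and no stereocentre arises since the carbinol carbon ends with two identical anisyl groups.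

Step 6
Reactants: 15 methyl 4-(2,4-dimethoxyphenyl)-3-[hydroxybis(4-methoxyphenyl)methyl]-2-[(4-methoxyphenyl)ethynyl]benzoate
Product: 16 {6-(2,4-dimethoxyphenyl)-3-(hydroxymethyl)-2-[(4-methoxyphenyl)ethynyl]phenyl}bis(4-methoxyphenyl)methanol
Conditions: i-Bu2AlH (4 equiv), CH2Cl2, −78 to 0 °C; aq. KNaC4H4O6 work-up
Reagents that add atoms: none
Why: Hydride reduction of the aryl ester with i-Bu2AlH to the benzylic alcohol is routine at low temperature, where the tertiary alcohol only consumes one equivalent as its aluminium alkoxide and the diaryl alkyne is not hydroaluminated.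

Step 7
Reactants: 16 {6-(2,4-dimethoxyphenyl)-3-(hydroxymethyl)-2-[(4-methoxyphenyl)ethynyl]phenyl}bis(4-methoxyphenyl)methanol
Product: 18 selaginellin F, via benzylic bromide 17 (not isolated)
Conditions: BBr3 (10 equiv), CH2Cl2, −78 °C to rt; H2O, 0 °C; then CaCO3, acetone/H2O (1:1), 50 °C; dilute AcOH work-up
Reagents that add atoms: water, SMILES O
Why: BBr3 cleavage of the five aryl methyl ethers (Lewis-acid ether cleavage) also ionises the doubly para-oxygenated carbinol, so that the aqueous quench should deliver the quinone methide by net loss of water, and the benzylic bromide formed from the primary alcohol under these conditions is returned to the alcohol by solvolysis in CaCO3-buffered aqueous acetone.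

**Compound list**

1 | 3-(4-methoxyphenyl)propiolic acid | COc1ccc(cc1)C#CC(=O)O | starting material
2 | potassium methyl malonate | COC(=O)CC(=O)[O-].[K+] | starting material
3 | 1-(1H-imidazol-1-yl)-3-(4-methoxyphenyl)prop-2-yn-1-one | COc1ccc(cc1)C#CC(=O)n1ccnc1 | intermediate
4 | 2-(methoxycarbonyl)-5-(4-methoxyphenyl)-3-oxopent-4-ynoic acid (racemic, enolisable centre) | COC(=O)C(C(=O)O)C(=O)C#Cc1ccc(OC)cc1 | intermediate
5 | methyl 5-(4-methoxyphenyl)-3-oxopent-4-ynoate | COC(=O)CC(=O)C#Cc1ccc(OC)cc1 | intermediate
6 | methyl propiolate | C#CC(=O)OC | starting material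
7 | dimethyl (Z)-4-[3-(4-methoxyphenyl)prop-2-ynoyl]pent-2-enedioate (racemic, enolisable; alkene isomers interconvert through the anion, the Z isomer that lactonises is drawn) | COC(=O)/C=C\C(C(=O)OC)C(=O)C#Cc1ccc(OC)cc1 | intermediate
8 | methyl 6-[(4-methoxyphenyl)ethynyl]-2-oxo-2H-pyran-5-carboxylate | COC(=O)C1=C(C#Cc2ccc(OC)cc2)OC(=O)C=C1 | intermediate
9 | 1-ethynyl-2,4-dimethoxybenzene | C#Cc1ccc(OC)cc1OC | starting material
10 | 4-methoxybenzoyl chloride | COc1ccc(cc1)C(Cl)=O | starting material
11 | 3-(2,4-dimethoxyphenyl)-1-(4-methoxyphenyl)prop-2-yn-1-one | COc1ccc(cc1)C(=O)C#Cc1ccc(OC)cc1OC | intermediate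
12 | methyl 8-(2,4-dimethoxyphenyl)-7-(4-methoxybenzoyl)-1-[(4-methoxyphenyl)ethynyl]-3-oxo-2-oxabicyclo[2.2.2]octa-5,7-diene-6-carboxylate (racemic, bridgeheads tied by the bicycle, one enantiomer drawn) | O=C1O[C@@]2(C#Cc3ccc(OC)cc3)C(C(=O)OC)=C[C@@H]1C(c1ccc(OC)cc1OC)=C2C(=O)c1ccc(OC)cc1 | intermediate
13 | methyl 4-(2,4-dimethoxyphenyl)-3-(4-methoxybenzoyl)-2-[(4-methoxyphenyl)ethynyl]benzoate | COC(=O)c1ccc(-c2ccc(OC)cc2OC)c(C(=O)c2ccc(OC)cc2)c1C#Cc1ccc(OC)cc1 | intermediate
14 | 4-methoxyphenylmagnesium bromide | COc1ccc(cc1)[Mg]Br | starting material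
15 | methyl 4-(2,4-dimethoxyphenyl)-3-[hydroxybis(4-methoxyphenyl)methyl]-2-[(4-methoxyphenyl)ethynyl]benzoate | COC(=O)c1ccc(-c2ccc(OC)cc2OC)c(C(O)(c2ccc(OC)cc2)c2ccc(OC)cc2)c1C#Cc1ccc(OC)cc1 | intermediate
16 | {6-(2,4-dimethoxyphenyl)-3-(hydroxymethyl)-2-[(4-methoxyphenyl)ethynyl]phenyl}bis(4-methoxyphenyl)methanol | OCc1ccc(-c2ccc(OC)cc2OC)c(C(O)(c2ccc(OC)cc2)c2ccc(OC)cc2)c1C#Cc1ccc(OC)cc1 | intermediate
17 | 4-[[3-(bromomethyl)-6-(2,4-dihydroxyphenyl)-2-[(4-hydroxyphenyl)ethynyl]phenyl](4-hydroxyphenyl)methylidene]cyclohexa-2,5-dien-1-one | O=C1C=CC(=C(c2ccc(O)cc2)c2c(-c3ccc(O)cc3O)ccc(CBr)c2C#Cc2ccc(O)cc2)C=C1 | intermediate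
18 | selaginellin F, 4-[[6-(2,4-dihydroxyphenyl)-3-(hydroxymethyl)-2-[(4-hydroxyphenyl)ethynyl]phenyl](4-hydroxyphenyl)methylidene]cyclohexa-2,5-dien-1-one (no stereocentre) | O=C1C=CC(=C(c2ccc(O)cc2)c2c(-c3ccc(O)cc3O)ccc(CO)c2C#Cc2ccc(O)cc2)C=C1 | target

**Step count**

Total steps: 7. Longest linear sequence: 6 steps (1, 2, 4, 5, 6, 7) from acid 1; step 3 is a one-step branch.

**Steps most likely to fail**

Step 4. Bond formation at the fully substituted pyrone C6 may be so slow that thermal self-cycloaddition of the pyrone through its own triple bond, or erosion of the orientation, takes over. The fallback sets out from pyrone 8 and alkyne 9 and replaces the aroyl group of the dienophile by a smaller, more electron-poor ester. Alkyne 9 would be lithiated (n-BuLi, THF, −78 °C) and quenched with methyl chloroformate to give methyl 3-(2,4-dimethoxyphenyl)prop-2-ynoate F1. Heating 8 with F1 in 1,2-dichlorobenzene should give, through the bridged lactone dimethyl 8-(2,4-dimethoxyphenyl)-1-[(4-methoxyphenyl)ethynyl]-3-oxo-2-oxabicyclo[2.2.2]octa-5,7-diene-6,7-dicarboxylate F2, the diester dimethyl 4-(2,4-dimethoxyphenyl)-2-[(4-methoxyphenyl)ethynyl]benzene-1,3-dicarboxylate F3. i-Bu2AlH (2.2 equiv, toluene, −78 °C) should reduce only the ester with a free ortho position, giving methyl 6-(2,4-dimethoxyphenyl)-3-(hydroxymethyl)-2-[(4-methoxyphenyl)ethynyl]benzoate F4. An excess of 4-methoxyphenyllithium (from 4-bromoanisole and n-BuLi, THF, −78 °C to rt) would then add twice to the remaining hindered ester, and the route is rejoined at diol 16.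

Step 2. Conjugate addition of the enolate or of liberated methoxide to the ynone unit, or carbon-cyclisation of the adduct anion onto the ynone, may outrun O-lactonisation. The fallback sets out from acid 1 and builds the same adduct by enolate acylation instead of Michael addition. The imidazolide 3 (CDI, THF) would be added at −78 °C to the lithium enolate of dimethyl glutaconate (2 equiv, LiN(SiMe3)2, THF). Because the glutaconate anion is symmetric, C-acylation at either terminus gives the same acylglutaconate 7. After an acetic acid quench, 7 would be closed with catalytic p-TsOH in warm toluene, and the route is rejoined at pyrone 8 without the β-keto ester, methyl propiolate or an alkoxide base being present. This fallback makes no compound outside the list (F0).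

Step 7. Exchange of the benzylic hydroxyl for bromide during demethylation may be followed by incomplete hydrolysis, or by alkylation of the freed phenols by that bromide under the buffered aqueous conditions. The fallback sets out from crude bromide 17 and passes through an ester instead of direct hydrolysis. Displacement with KOAc in DMF at 40 °C, where acetate is too weak a base to form phenoxides, should give {4-(2,4-dihydroxyphenyl)-2-[(4-hydroxyphenyl)ethynyl]-3-[(4-hydroxyphenyl)(4-oxocyclohexa-2,5-dien-1-ylidene)methyl]phenyl}methyl acetate F5. K2CO3 in MeOH at rt followed by acidification with AcOH would cleave the acetate, and the route is rejoined at 18.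

**Further compounds**

F1 | step 4 | methyl 3-(2,4-dimethoxyphenyl)prop-2-ynoate | COC(=O)C#Cc1ccc(OC)cc1OC
F2 | step 4 | dimethyl 8-(2,4-dimethoxyphenyl)-1-[(4-methoxyphenyl)ethynyl]-3-oxo-2-oxabicyclo[2.2.2]octa-5,7-diene-6,7-dicarboxylate (racemic, one enantiomer drawn) | O=C1O[C@@]2(C#Cc3ccc(OC)cc3)C(C(=O)OC)=C[C@@H]1C(c1ccc(OC)cc1OC)=C2C(=O)OC
F3 | step 4 | dimethyl 4-(2,4-dimethoxyphenyl)-2-[(4-methoxyphenyl)ethynyl]benzene-1,3-dicarboxylate | COC(=O)c1ccc(-c2ccc(OC)cc2OC)c(C(=O)OC)c1C#Cc1ccc(OC)cc1
F4 | step 4 | methyl 6-(2,4-dimethoxyphenyl)-3-(hydroxymethyl)-2-[(4-methoxyphenyl)ethynyl]benzoate | OCc1ccc(-c2ccc(OC)cc2OC)c(C(=O)OC)c1C#Cc1ccc(OC)cc1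
F0 | step 2 | none | none
F5 | step 7 | {4-(2,4-dihydroxyphenyl)-2-[(4-hydroxyphenyl)ethynyl]-3-[(4-hydroxyphenyl)(4-oxocyclohexa-2,5-dien-1-ylidene)methyl]phenyl}methyl acetate | CC(=O)OCc1ccc(-c2ccc(O)cc2O)c(C(=C2C=CC(=O)C=C2)c2ccc(O)cc2)c1C#Cc1ccc(O)cc1
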